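**Retrosynthetic overview**

1. Target 17 comes from double O-methylation of 7,8-diol 16, which comes from oxidation of the C7–B bond of the 8-hydroxy-7-boryl-5-methoxyflavone 15.
2. Ring A of 15 is opened by a Dötz benzannulation: pyranon-3-yl methoxycarbene 12, ethynylboronate 13 and one CO ligand form C5–C6, C7–C8 and C8–C8a on the pyranone C3=C2 bond (flavone C4a=C8a).
3. Carbene 12 comes from acid chloride 8 and Na2Cr(CO)5, then Me3OBF4. The pyranone (ring C) comes from enaminone 4, acylated as its dienolate by aroyl chloride 2 and closed with acid.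
4. Feature on which the plan rests: ring A has oxygens at C5 and C8 para to each other, with C6–H and oxygenated C7 between them. These map onto carbene carbon (C5–OMe), alkyne CH (C6), alkyne C–B (C7, a masked OH) and inserted CO (C8–OH).
5. Ring order: ring B is bought (in 1), ring C is made in step 3, ring A is made last in step 7.

Key step: step 7

**Remarks on the chemistry**

- A tert-butyl ester is carried through the pyranone synthesis so that the acid is freed with TFA; aqueous hydroxide would open the 4-pyranone ring.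
- The first benzannulation product is taken to be the Cr(CO)3 complex of the new arene. It is demetalated with air, not with (NH4)2Ce(NO3)6, which would oxidize the 5-methoxy-8-hydroxy arene to the quinone.
- The push-pull C=C bond of 4 and 5 has no fixed geometry and is written without E/Z. The target has no stereocenter.
- In the SMILES, carbonyl ligands are written as =C=O on chromium. The η6 bond of 14 cannot be written and is shown as two dot-joined fragments.

**Route**

Step 1
Reactants: 1 2,3,4-trimethoxybenzoic acid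
Product: 2 2,3,4-trimethoxybenzoyl chloride
Conditions: (COCl)2, DMF (cat.), CH2Cl2, 0 °C to rt; evaporate
Reagents that add atoms: oxalyl chloride, O=C(Cl)C(=O)Cl
Why: Vilsmeier-catalysed conversion of a carboxylic acid to its chloride, with only gaseous by-products, should give 2 clean enough for direct use.

Step 2
Reactants: 3 tert-butyl acetoacetate
Product: 4 tert-butyl 2-[(dimethylamino)methylene]-3-oxobutanoate
Conditions: Me2NCH(OMe)2 (1.1 equiv), neat, rt to 50 °C; remove MeOH
Reagents that add atoms: N,N-dimethylformamide dimethyl acetal, COC(OC)N(C)C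
Why: Condensation of the active methylene of a β-keto ester with an amide acetal (enaminone formation) installs the one-carbon unit that later becomes C8a.

Step 3
Reactants: 4 tert-butyl 2-[(dimethylamino)methylene]-3-oxobutanoate; 2 2,3,4-trimethoxybenzoyl chloride
Product: 6 tert-butyl 4-oxo-6-(2,3,4-trimethoxyphenyl)-4H-pyran-3-carboxylate, via acylated enaminone 5 (not isolated)
Conditions: LiN(SiMe3)2 (2.5 equiv), THF, −78 °C; 2, −78 °C; then 1 M aq HCl, 0 °C to rt
Reagents that add atoms: none
Why: The base deprotonates the acetyl methyl group of the vinylogous amide, the dienolate is C-acylated by 2 to diketone 5 (held as its enolate by the extra base), and on acidification the aryl-ketone enol oxygen adds to the aminomethylene carbon and expels dimethylamine, an addition–elimination that closes the 4-pyranone (known enaminone-anion acylation route to 4-pyranone-3-carboxylates).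

Step 4
Reactants: 6 tert-butyl 4-oxo-6-(2,3,4-trimethoxyphenyl)-4H-pyran-3-carboxylate
Product: 7 4-oxo-6-(2,3,4-trimethoxyphenyl)-4H-pyran-3-carboxylic acid
Conditions: TFA, CH2Cl2, rt
Reagents that add atoms: none
Why: Acidolysis of the tert-butyl ester through the tert-butyl cation frees the acid without base, so the hydroxide-sensitive pyranone and the aryl methyl ethers should survive.

Step 5
Reactants: 7 4-oxo-6-(2,3,4-trimethoxyphenyl)-4H-pyran-3-carboxylic acid
Product: 8 4-oxo-6-(2,3,4-trimethoxyphenyl)-4H-pyran-3-carbonyl chloride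
Conditions: (COCl)2 (1.05 equiv), DMF (cat.), CH2Cl2, 0 °C to rt; evaporate, use crude
Reagents that add atoms: oxalyl chloride, O=C(Cl)C(=O)Cl
Why: Acid chloride formation as for chromone-3-carbonyl chlorides; the carboxylic acid reacts much faster than the vinylogous-ester carbonyl, and near-stoichiometric reagent at low temperature should prevent 4-chloropyrylium formation.

Step 6
Reactants: 8 4-oxo-6-(2,3,4-trimethoxyphenyl)-4H-pyran-3-carbonyl chloride; 9 chromium hexacarbonyl, Cr(CO)6
Product: 12 pentacarbonyl{methoxy[4-oxo-6-(2,3,4-trimethoxyphenyl)-4H-pyran-3-yl]methylene}chromium, via disodium pentacarbonylchromate 10 (not isolated), via sodium acylchromate 11 (not isolated)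
Conditions: Cr(CO)6, NaC10H8 (sodium naphthalenide, 2.0 equiv), THF, −78 to 0 °C; 8, THF, −78 °C; then Me3OBF4 (1.0 equiv), CH2Cl2, 0 °C
Reagents that add atoms: trimethyloxonium tetrafluoroborate, C[O+](C)C.F[B-](F)(F)F
Why: This is the Semmelhack–Hegedus route to alkoxycarbene complexes, in which the Cr(CO)5 dianion is acylated at chromium by an acid chloride and the acylate oxygen is then methylated by the oxonium salt; it is chosen because a 3-lithio-4-pyranone for the organolithium route is not accessible, and one equivalent of Me3OBF4 should alkylate the anionic acylate oxygen ahead of the neutral pyranone carbonyl.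

Step 7
Reactants: 12 pentacarbonyl{methoxy[4-oxo-6-(2,3,4-trimethoxyphenyl)-4H-pyran-3-yl]methylene}chromium; 13 2-ethynyl-4,4,5,5-tetramethyl-1,3,2-dioxaborolane
Product: 15 8-hydroxy-5-methoxy-7-(4,4,5,5-tetramethyl-1,3,2-dioxaborolan-2-yl)-2-(2,3,4-trimethoxyphenyl)-4H-chromen-4-one, via tricarbonylchromium arene complex 14 (not isolated)
Conditions: 13 (2 equiv), THF, 50 °C, Ar; then air, Et2O, daylight, rt
Reagents that add atoms: none
Why: Proposed new method: thermal loss of one CO from 12 (the pyranone C4 carbonyl oxygen can hold the vacant site as a hemilabile chelate) lets 13 insert into the Cr=C bond with its CH terminus bonding to the carbene carbon (C5–C6), CO insertion at the new boryl-bearing carbene carbon gives a chromium-bound dienylketene (C7–C8), and ring closure of the ketene carbon onto pyranone C2 (C8–C8a) followed by enolization gives the Cr(CO)3-bound phenol 14, which air oxidation should free as 15. The closest known reaction type is the Dötz benzannulation of alkenyl(methoxy)carbene pentacarbonylchromium complexes with alkynylboronic esters, which gives ortho-borylated hydroquinone monomethyl ethers; a 4-pyranon-3-yl carbene has not been used in it. Ring A, the only ring formed, closes by 6π electrocyclization of the dienylketene across the existing pyranone C3=C2 bond (flavone C4a=C8a), and no stereocenter is created. Three selectivities are needed: the boryl-bearing alkyne carbon must end next to the CO-derived C8, which the terminal alkyne secures because its larger boryl end is placed away from the carbene substituents; CO insertion must beat cyclopentannulation, which the methoxy donor, the alkenyl (weakly aromatic) character of the pyranone C2=C3 bond and THF as solvent favour; and the cyclohexadienone must aromatize, which the hydrogen on pyranone C2 allows.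

Step 8
Reactants: 15 8-hydroxy-5-methoxy-7-(4,4,5,5-tetramethyl-1,3,2-dioxaborolan-2-yl)-2-(2,3,4-trimethoxyphenyl)-4H-chromen-4-one
Product: 16 7,8-dihydroxy-5-methoxy-2-(2,3,4-trimethoxyphenyl)-4H-chromen-4-one
Conditions: 30% aq H2O2 (1.5 equiv), NaHCO3, THF/H2O, 0 °C to rt, Ar; then aq Na2S2O3
Reagents that add atoms: hydrogen peroxide, OO
Why: Ipso-hydroxylation of an arylboronic ester (hydroperoxide adds to boron, the aryl group migrates from boron to oxygen, the borate hydrolyses); bicarbonate buffering, limited peroxide and exclusion of air should spare the electron-rich catechol and the flavone enone.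

Step 9
Reactants: 16 7,8-dihydroxy-5-methoxy-2-(2,3,4-trimethoxyphenyl)-4H-chromen-4-one
Product: 17 2',3',4',5,7,8-hexamethoxyflavone (5,7,8-trimethoxy-2-(2,3,4-trimethoxyphenyl)-4H-chromen-4-one)
Conditions: Me2SO4 (3 equiv), K2CO3, acetone, reflux, Ar
Reagents that add atoms: dimethyl sulfate, COS(=O)(=O)OC
Why: Williamson O-methylation of both phenols (the 7-OH is para to the carbonyl-bearing C4a and acidic, the 8-OH follows with excess reagent) is the standard way to permethylate hydroxyflavones and should give the target.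

**Compound list**

1 | 2,3,4-trimethoxybenzoic acid | COc1ccc(C(=O)O)c(OC)c1OC | starting material
2 | 2,3,4-trimethoxybenzoyl chloride | COc1ccc(C(=O)Cl)c(OC)c1OC | intermediate
3 | tert-butyl acetoacetate | CC(=O)CC(=O)OC(C)(C)C | starting material
4 | tert-butyl 2-[(dimethylamino)methylene]-3-oxobutanoate | CC(=O)C(=CN(C)C)C(=O)OC(C)(C)C | intermediate
5 | tert-butyl 2-[(dimethylamino)methylene]-3,5-dioxo-5-(2,3,4-trimethoxyphenyl)pentanoate (not isolated) | CN(C)C=C(C(=O)OC(C)(C)C)C(=O)CC(=O)c1ccc(OC)c(OC)c1OC | intermediate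
6 | tert-butyl 4-oxo-6-(2,3,4-trimethoxyphenyl)-4H-pyran-3-carboxylate | COc1ccc(-c2cc(=O)c(C(=O)OC(C)(C)C)co2)c(OC)c1OC | intermediate
7 | 4-oxo-6-(2,3,4-trimethoxyphenyl)-4H-pyran-3-carboxylic acid | COc1ccc(-c2cc(=O)c(C(=O)O)co2)c(OC)c1OC | intermediate
8 | 4-oxo-6-(2,3,4-trimethoxyphenyl)-4H-pyran-3-carbonyl chloride | COc1ccc(-c2cc(=O)c(C(=O)Cl)co2)c(OC)c1OC | intermediate
9 | chromium hexacarbonyl, Cr(CO)6 | O=C=[Cr](=C=O)(=C=O)(=C=O)(=C=O)=C=O | starting material
10 | disodium pentacarbonylchromate, Na2Cr(CO)5 (not isolated) | [Na+].[Na+].O=C=[Cr-2](=C=O)(=C=O)(=C=O)=C=O | intermediate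
11 | sodium pentacarbonyl[4-oxo-6-(2,3,4-trimethoxyphenyl)-4H-pyran-3-carbonyl]chromate (not isolated) | [Na+].[O-]C(c1coc(-c2ccc(OC)c(OC)c2OC)cc1=O)=[Cr](=C=O)(=C=O)(=C=O)(=C=O)=C=O | intermediate
12 | pentacarbonyl{methoxy[4-oxo-6-(2,3,4-trimethoxyphenyl)-4H-pyran-3-yl]methylene}chromium | COC(c1coc(-c2ccc(OC)c(OC)c2OC)cc1=O)=[Cr](=C=O)(=C=O)(=C=O)(=C=O)=C=O | intermediate
13 | 2-ethynyl-4,4,5,5-tetramethyl-1,3,2-dioxaborolane | C#CB1OC(C)(C)C(C)(C)O1 | starting material
14 | tricarbonyl(η6-arene)chromium complex of 15, Cr(CO)3 bound to ring A (not isolated) | COc1cc(B2OC(C)(C)C(C)(C)O2)c(O)c2oc(-c3ccc(OC)c(OC)c3OC)cc(=O)c12.O=C=[Cr](=C=O)=C=O | intermediate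
15 | 8-hydroxy-5-methoxy-7-(4,4,5,5-tetramethyl-1,3,2-dioxaborolan-2-yl)-2-(2,3,4-trimethoxyphenyl)-4H-chromen-4-one | COc1cc(B2OC(C)(C)C(C)(C)O2)c(O)c2oc(-c3ccc(OC)c(OC)c3OC)cc(=O)c12 | intermediate
16 | 7,8-dihydroxy-5-methoxy-2-(2,3,4-trimethoxyphenyl)-4H-chromen-4-one | COc1cc(O)c(O)c2oc(-c3ccc(OC)c(OC)c3OC)cc(=O)c12 | intermediate
17 | 2',3',4',5,7,8-hexamethoxyflavone | COc1ccc(-c2cc(=O)c3c(OC)cc(OC)c(OC)c3o2)c(OC)c1OC | target

**Step count**

Total: 9 steps. Longest linear sequence: 8 steps (3 → 4 → 6 → 7 → 8 → 12 → 15 → 16 → 17).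

**Steps most likely to fail**

Step 7 (proposed new method). The alkyne may insert in the opposite sense. The vinylcarbene may close without CO insertion (cyclopentannulation) or be captured by the pyranone carbonyl oxygen. The terminal alkyne may oligomerize at chromium. The C–B bond may be lost by protodeboronation during demetalation.
The fallback uses known chemistry, sets out from 2 and comes back at 17. Acid chloride 2 would acylate the known phenol 2'-hydroxy-3',4',6'-trimethoxyacetophenone F1 (pyridine, rt; F1 is obtainable from 1,2,3,5-tetramethoxybenzene by Friedel–Crafts acetylation with AlCl3) to give 2-acetyl-3,5,6-trimethoxyphenyl 2,3,4-trimethoxybenzoate F2. KOH in pyridine at 50 °C would bring about the Baker–Venkataraman acyl shift to 1-(2-hydroxy-3,4,6-trimethoxyphenyl)-3-(2,3,4-trimethoxyphenyl)propane-1,3-dione F3. H2SO4 (cat.) in AcOH at 90 °C would cyclodehydrate F3 to 17.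

Step 6. The chromate dianion may transfer an electron to the pyranone or add to its C2 position instead of the acid chloride carbonyl. The oxonium salt may methylate the pyranone carbonyl oxygen to a pyrylium salt.
The fallback reverses the polarity (nucleophilic pyranonyl metal plus Cr(CO)6, the Fischer route), sets out from 2 and 9 and comes back at 12. (E)-4-(Dimethylamino)but-3-en-2-one F4 would be iodinated at its α-carbon with N-iodosuccinimide (CH2Cl2, 0 °C) to 4-(dimethylamino)-3-iodobut-3-en-2-one F5. Its dienolate (LiN(SiMe3)2, THF, −78 °C) would be acylated by 2 to 1-(dimethylamino)-2-iodo-5-(2,3,4-trimethoxyphenyl)pent-1-ene-3,5-dione F6, which on aqueous HCl would close to 5-iodo-2-(2,3,4-trimethoxyphenyl)-4H-pyran-4-one F7, with the iodine fixed at the carbon that bore it in F5. Iodine–magnesium exchange (iPrMgCl·LiCl, THF, −40 °C) would give chloro[4-oxo-6-(2,3,4-trimethoxyphenyl)-4H-pyran-3-yl]magnesium F8. Addition of F8 to Cr(CO)6 9 would give the chloromagnesium acylchromate F9, and Me3OBF4 (1.0 equiv, CH2Cl2, 0 °C) would methylate it to 12.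

Step 8. The electron-rich 5-methoxy-8-hydroxy ring and the catechol formed from it may be oxidized further to a quinone by peroxide under base. The C7–B bond may be lost by protodeboronation before it is oxidized.
The fallback caps the C8 phenol before the C7 oxygen is unveiled, sets out from 15 and comes back at 17. MeI and K2CO3 in acetone would give 5,8-dimethoxy-7-(4,4,5,5-tetramethyl-1,3,2-dioxaborolan-2-yl)-2-(2,3,4-trimethoxyphenyl)-4H-chromen-4-one F10. H2O2 and NaOH in THF at 0 °C would give the single, less oxidizable phenol 7-hydroxy-5,8-dimethoxy-2-(2,3,4-trimethoxyphenyl)-4H-chromen-4-one F11. Me2SO4 and K2CO3 in acetone would then give 17.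

**Further compounds**

F1 | step 7 | 1-(2-hydroxy-3,4,6-trimethoxyphenyl)ethanone (2'-hydroxy-3',4',6'-trimethoxyacetophenone) | CC(=O)c1c(O)c(OC)c(OC)cc1OC
F2 | step 7 | 2-acetyl-3,5,6-trimethoxyphenyl 2,3,4-trimethoxybenzoate | CC(=O)c1c(OC(=O)c2ccc(OC)c(OC)c2OC)c(OC)c(OC)cc1OC
F3 | step 7 | 1-(2-hydroxy-3,4,6-trimethoxyphenyl)-3-(2,3,4-trimethoxyphenyl)propane-1,3-dione | COc1ccc(C(=O)CC(=O)c2c(O)c(OC)c(OC)cc2OC)c(OC)c1OC
F4 | step 6 | (E)-4-(dimethylamino)but-3-en-2-one | CC(=O)/C=C/N(C)C
F5 | step 6 | 4-(dimethylamino)-3-iodobut-3-en-2-one | CC(=O)C(I)=CN(C)C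
F6 | step 6 | 1-(dimethylamino)-2-iodo-5-(2,3,4-trimethoxyphenyl)pent-1-ene-3,5-dione | CN(C)C=C(I)C(=O)CC(=O)c1ccc(OC)c(OC)c1OC
F7 | step 6 | 5-iodo-2-(2,3,4-trimethoxyphenyl)-4H-pyran-4-one | COc1ccc(-c2cc(=O)c(I)co2)c(OC)c1OC
F8 | step 6 | chloro[4-oxo-6-(2,3,4-trimethoxyphenyl)-4H-pyran-3-yl]magnesium | COc1ccc(-c2cc(=O)c([Mg]Cl)co2)c(OC)c1OC
F9 | step 6 | chloromagnesium pentacarbonyl[4-oxo-6-(2,3,4-trimethoxyphenyl)-4H-pyran-3-carbonyl]chromate | Cl[Mg+].[O-]C(c1coc(-c2ccc(OC)c(OC)c2OC)cc1=O)=[Cr](=C=O)(=C=O)(=C=O)(=C=O)=C=O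
F10 | step 8 | 5,8-dimethoxy-7-(4,4,5,5-tetramethyl-1,3,2-dioxaborolan-2-yl)-2-(2,3,4-trimethoxyphenyl)-4H-chromen-4-one | COc1cc(B2OC(C)(C)C(C)(C)O2)c(OC)c2oc(-c3ccc(OC)c(OC)c3OC)cc(=O)c12
F11 | step 8 | 7-hydroxy-5,8-dimethoxy-2-(2,3,4-trimethoxyphenyl)-4H-chromen-4-one | COc1cc(O)c(OC)c2oc(-c3ccc(OC)c(OC)c3OC)cc(=O)c12
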